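**Plan**

1. Numbering: O1–O2–C3(CH2CO2H)–C4(Me)–C5–C6(Me)(side chain); C8 is the side-chain stereocentre. Retrosynthesis: cut C3–CH2CO2H (peroxycarbenium ion at C3 plus a silyl ketene acetal), take the O–O unit out of the 1,2-dioxan-3-ol to leave the cyclobutanol C3(OH)–C4–C5–C6, cut C4–CH3, take the cyclobutanone back to a methyl ketone plus a cyclopropyl unit, and cut C8–CH3.
2. Forward: chain ketone → 2,2-disubstituted cyclobutanone (cyclopropyl sulfonium annulation) → α-methylation → cyclobutanol → aerobic ring expansion to the six-membered peroxide → acetate side chain at C3 → acid.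
3. Enabling feature: a strained four-membered carbocycle in which carbinol carbon C3 is bonded to the fully substituted C6. The alkoxy radical on C3 breaks C3–C6 (strain release, tertiary radical), O2 adds at C6, and the hydroperoxide closes on the C3 aldehyde.
4. Stereochemistry: C8 by Cu/Josiphos conjugate methylation; C4 by RAMP-hydrazone methylation; C3 by substrate control (axial attack on the peroxycarbenium ion with 4-Me equatorial).
5. C6 arises from a planar radical with no face bias and is not controlled; the two C6 diastereomers are separated by chromatography at the ester stage and only the 6R isomer is carried on. The cyclobutane centres at C3 and C6 need no control because the key step erases both.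

Key step: step 9

Assumption: the Josiphos enantiomer giving the 4R ketone (step 3) and the choice of RAMP for the 4S methyl centre (step 6) follow the accepted models for linear enones and cyclic SAMP/RAMP azaenolates; if either sense is opposite, the mirror-image ligand or SAMP is used with no other change.
Assumption: 10-phenyldecan-1-ol is taken as a catalogue compound.

Step 1
Reactants: 1 10-phenyldecan-1-ol
Product: 2 10-phenyldecanal
Conditions: TEMPO (cat.), PhI(OAc)2, CH2Cl2, rt
Reagents that add atoms: none
Why: Oxoammonium (TEMPO/PhI(OAc)2) oxidation of a primary alcohol stops at the aldehyde, and nothing else in 1 is oxidisable.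

Step 2
Reactants: 2 10-phenyldecanal; 3 1-(triphenylphosphoranylidene)propan-2-one
Product: 4 (3E)-13-phenyltridec-3-en-2-one
Conditions: toluene, 80 °C
Reagents that add atoms: 1-(triphenylphosphoranylidene)propan-2-one (3), CC(=O)C=P(c1ccccc1)(c1ccccc1)c1ccccc1
Why: Wittig olefination with a stabilised acyl ylide should give the E-enone selectively.

Step 3
Reactants: 4 (3E)-13-phenyltridec-3-en-2-one
Product: 5 (4R)-4-methyl-13-phenyltridecan-2-one
Conditions: CuBr·SMe2 (5 mol%), Josiphos (6 mol%, enantiomer giving 4R), MeMgBr, t-BuOMe, −75 °C; then aq. NH4Cl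
Reagents that add atoms: methylmagnesium bromide, C[Mg]Br
Why: Copper/ferrocenyl-diphosphine catalysed asymmetric conjugate addition of a Grignard reagent to a linear aliphatic enone sets C8 by catalyst control of the enone face, and the cuprate pathway suppresses 1,2-addition.

Step 4
Reactants: 5 (4R)-4-methyl-13-phenyltridecan-2-one; 6 cyclopropyldiphenylsulfonium tetrafluoroborate
Product: 8 2-methyl-2-[(2R)-2-methyl-11-phenylundecyl]cyclobutan-1-one (C2 epimer mixture), via oxaspiropentane 7 (not isolated)
Conditions: KOH, DMSO, rt; then HBF4 (cat.), Et2O, rt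
Reagents that add atoms: cyclopropyldiphenylsulfonium tetrafluoroborate (6), c1ccccc1[S+](C1CC1)c1ccccc1.F[B-](F)(F)F
Why: Trost cyclobutanone annulation: the sulfonium cyclopropylide adds to the ketone and closes to the oxaspiropentane, whose acid-triggered cyclopropylcarbinyl-to-cyclobutyl shift gives the 2,2-disubstituted cyclobutanone; the new quaternary centre forms as both epimers, which is harmless because it becomes the planar radical of step 9.

Step 5
Reactants: 8 2-methyl-2-[(2R)-2-methyl-11-phenylundecyl]cyclobutan-1-one; 9 (2R)-2-(methoxymethyl)pyrrolidin-1-amine (RAMP)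
Product: 10 RAMP hydrazone of 8, (2R)-2-(methoxymethyl)-N-{2-methyl-2-[(2R)-2-methyl-11-phenylundecyl]cyclobutylidene}pyrrolidin-1-amine
Conditions: cyclohexane, 60 °C, 4 Å MS
Reagents that add atoms: (2R)-2-(methoxymethyl)pyrrolidin-1-amine (9), COC[C@H]1CCCN1N
Why: Hydrazone condensation on the electrophilic cyclobutanone carbonyl, with the amino group expected syn to the only α-CH2 because the other α-carbon is quaternary.

Step 6
Reactants: 10 RAMP hydrazone of 8
Product: 11 (2R)-N-{(4S)-2,4-dimethyl-2-[(2R)-2-methyl-11-phenylundecyl]cyclobutylidene}-2-(methoxymethyl)pyrrolidin-1-amine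
Conditions: LDA, THF, 0 °C; then MeI, −100 → −78 °C
Reagents that add atoms: iodomethane, CI
Why: Enders SAMP/RAMP alkylation: only one α-position can be deprotonated, and the lithium-chelated azaenolate is methylated on the face left open by the methoxymethylpyrrolidine, which sets C4 as S by auxiliary control.

Step 7
Reactants: 11 methylated RAMP hydrazone
Product: 12 (4S)-2,4-dimethyl-2-[(2R)-2-methyl-11-phenylundecyl]cyclobutan-1-one (C2 epimer mixture)
Conditions: sat. aq. oxalic acid, Et2O, rt
Reagents that add atoms: water, O
Why: Two-phase oxalic acid hydrolysis of an Enders hydrazone releases the ketone under conditions too mild to epimerise the α-methyl centre, and the auxiliary is recovered.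

Step 8
Reactants: 12 (4S)-2,4-dimethyl-2-[(2R)-2-methyl-11-phenylundecyl]cyclobutan-1-one
Product: 13 (4S)-2,4-dimethyl-2-[(2R)-2-methyl-11-phenylundecyl]cyclobutan-1-ol (C1/C2 epimer mixture)
Conditions: NaBH4, MeOH, −40 °C
Reagents that add atoms: none
Why: Borohydride reduction of the strained ketone at low temperature should outrun enolisation, and the carbinol configuration is irrelevant because step 9 turns this carbon into a carbonyl.

Step 9
Reactants: 13 (4S)-2,4-dimethyl-2-[(2R)-2-methyl-11-phenylundecyl]cyclobutan-1-ol
Product: 16 (4S)-4,6-dimethyl-6-[(2R)-2-methyl-11-phenylundecyl]-1,2-dioxan-3-ol (C3/C6 epimer mixture), via tertiary alkyl radical 14 (not isolated), via hydroperoxy aldehyde 15 (not isolated)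
Conditions: Co(acac)2 (20 mol%), O2 (1 atm), ClCH2CH2Cl, rt
Reagents that add atoms: dioxygen, O=O
Why: Co(II)/O2 turns the carbinol into a cobalt(III) alkoxide/alkoxy radical whose strained ring undergoes β-scission of the C3–C6 bond to the γ-formyl tertiary radical 14; this captures triplet O2, and the peroxyl radical is reduced to hydroperoxide 15 with return of the catalyst. The closest known reaction type is the cobalt- or manganese-catalysed aerobic ring expansion of cyclopropanols and cyclobutanols to 1,2-dioxolan-3-ols and 1,2-dioxan-3-ols. The six-membered ring closes by 6-exo-trig addition of the hydroperoxide oxygen to the C3 aldehyde (reversible hemiacetalisation), so the four ring carbons are kept and O–O is inserted into the former C3–C6 bond. C4 is not touched and keeps its S configuration, C3 is a hemiacetal centre that is reset in step 11, and C6 is created from a planar radical with no element able to bias the face, so both C6 epimers are expected. The step needs regioselective scission (C3–C6, not C3–C4), which the fully substituted C6 secures through the tertiary radical, and chemoselectivity over plain oxidation to ketone 12, which ring strain should favour.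

Step 10
Reactants: 16 (4S)-4,6-dimethyl-6-[(2R)-2-methyl-11-phenylundecyl]-1,2-dioxan-3-ol
Product: 17 (4S)-4,6-dimethyl-6-[(2R)-2-methyl-11-phenylundecyl]-1,2-dioxan-3-yl acetate (C3/C6 epimer mixture)
Conditions: Ac2O, pyridine, DMAP (cat.), CH2Cl2, 0 °C
Reagents that add atoms: acetic anhydride, CC(=O)OC(C)=O
Why: Acylation of the peroxy-hemiacetal hydroxyl gives the acetate leaving group, and the weak amine base should avoid Kornblum–DeLaMare cleavage at C3–H.

Step 11
Reactants: 17 (4S)-4,6-dimethyl-6-[(2R)-2-methyl-11-phenylundecyl]-1,2-dioxan-3-yl acetate; 18 tert-butyl[(1-methoxyethenyl)oxy]dimethylsilane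
Product: 19 methyl 2-{(3S,4S,6R)-4,6-dimethyl-6-[(2R)-2-methyl-11-phenylundecyl]-1,2-dioxan-3-yl}acetate
Conditions: TMSOTf (cat.), CH2Cl2, −78 °C; then silica gel chromatography to separate the two C6 diastereomers, of which the 6R isomer is kept
Reagents that add atoms: tert-butyl[(1-methoxyethenyl)oxy]dimethylsilane (18), C=C(OC)O[Si](C)(C)C(C)(C)C
Why: Lewis-acid ionisation gives the peroxycarbenium ion at C3, which is trapped in a Mukaiyama-type addition; with 4-Me equatorial in the half-chair, stereoelectronically preferred axial attack should give the 3,4-cis (3S) product in both C6 series, after which the two C6 diastereomers, each now a single compound, are separated and only the 6R isomer goes on.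

Step 12
Reactants: 19 methyl 2-{(3S,4S,6R)-4,6-dimethyl-6-[(2R)-2-methyl-11-phenylundecyl]-1,2-dioxan-3-yl}acetate
Product: 20 2-{(3S,4S,6R)-4,6-dimethyl-6-[(2R)-2-methyl-11-phenylundecyl]-1,2-dioxan-3-yl}acetic acid
Conditions: LiOH, THF/H2O, 0 °C; then 1 M HCl to pH 3
Reagents that add atoms: lithium hydroxide, [Li+].[OH-]
Why: Cold saponification of the methyl ester should leave the dialkyl peroxide intact, and carboxylate formation removes the α-acidity that could trigger β-elimination of the peroxide.

**Compound list**

1 | 10-phenyldecan-1-ol | OCCCCCCCCCCc1ccccc1 | starting material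
2 | 10-phenyldecanal | O=CCCCCCCCCCc1ccccc1 | intermediate
3 | 1-(triphenylphosphoranylidene)propan-2-one | CC(=O)C=P(c1ccccc1)(c1ccccc1)c1ccccc1 | starting material
4 | (3E)-13-phenyltridec-3-en-2-one | CC(=O)/C=C/CCCCCCCCCc1ccccc1 | intermediate
5 | (4R)-4-methyl-13-phenyltridecan-2-one | C[C@H](CCCCCCCCCc1ccccc1)CC(C)=O | intermediate
6 | cyclopropyldiphenylsulfonium tetrafluoroborate | c1ccccc1[S+](C1CC1)c1ccccc1.F[B-](F)(F)F | starting material
7 | 2-methyl-2-[(2R)-2-methyl-11-phenylundecyl]-1-oxaspiro[2.2]pentane (C2 epimers) | C[C@H](CCCCCCCCCc1ccccc1)CC1(C)OC12CC2 | intermediate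
8 | 2-methyl-2-[(2R)-2-methyl-11-phenylundecyl]cyclobutan-1-one (C2 epimers) | C[C@H](CCCCCCCCCc1ccccc1)CC1(C)CCC1=O | intermediate
9 | (2R)-2-(methoxymethyl)pyrrolidin-1-amine (RAMP) | COC[C@H]1CCCN1N | starting material
10 | (2R)-2-(methoxymethyl)-N-{2-methyl-2-[(2R)-2-methyl-11-phenylundecyl]cyclobutylidene}pyrrolidin-1-amine | C[C@H](CCCCCCCCCc1ccccc1)CC1(C)CCC1=NN1CCC[C@@H]1COC | intermediate
11 | (2R)-N-{(4S)-2,4-dimethyl-2-[(2R)-2-methyl-11-phenylundecyl]cyclobutylidene}-2-(methoxymethyl)pyrrolidin-1-amine | C[C@H](CCCCCCCCCc1ccccc1)CC1(C)C[C@H](C)C1=NN1CCC[C@@H]1COC | intermediate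
12 | (4S)-2,4-dimethyl-2-[(2R)-2-methyl-11-phenylundecyl]cyclobutan-1-one (C2 epimers) | C[C@H](CCCCCCCCCc1ccccc1)CC1(C)C[C@H](C)C1=O | intermediate
13 | (4S)-2,4-dimethyl-2-[(2R)-2-methyl-11-phenylundecyl]cyclobutan-1-ol (C1 and C2 epimers) | C[C@H](CCCCCCCCCc1ccccc1)CC1(C)C[C@H](C)C1O | intermediate
14 | (2S,6R)-2,4,6-trimethyl-1-oxo-15-phenylpentadecan-4-yl radical | C[C@H](CCCCCCCCCc1ccccc1)C[C](C)C[C@H](C)C=O | intermediate
15 | (2S,6R)-4-hydroperoxy-2,4,6-trimethyl-15-phenylpentadecanal (C4 epimers) | C[C@H](CCCCCCCCCc1ccccc1)CC(C)(OO)C[C@H](C)C=O | intermediate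
16 | (4S)-4,6-dimethyl-6-[(2R)-2-methyl-11-phenylundecyl]-1,2-dioxan-3-ol (C3 and C6 epimers) | C[C@H](CCCCCCCCCc1ccccc1)CC1(C)C[C@H](C)C(O)OO1 | intermediate
17 | (4S)-4,6-dimethyl-6-[(2R)-2-methyl-11-phenylundecyl]-1,2-dioxan-3-yl acetate (C3 and C6 epimers) | C[C@H](CCCCCCCCCc1ccccc1)CC1(C)C[C@H](C)C(OC(C)=O)OO1 | intermediate
18 | tert-butyl[(1-methoxyethenyl)oxy]dimethylsilane | C=C(OC)O[Si](C)(C)C(C)(C)C | starting material
19 | methyl 2-{(3S,4S,6R)-4,6-dimethyl-6-[(2R)-2-methyl-11-phenylundecyl]-1,2-dioxan-3-yl}acetate (single diastereomer after chromatography) | C[C@H](CCCCCCCCCc1ccccc1)C[C@]1(C)C[C@H](C)[C@H](CC(=O)OC)OO1 | intermediate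
20 | 2-{(3S,4S,6R)-4,6-dimethyl-6-[(2R)-2-methyl-11-phenylundecyl]-1,2-dioxan-3-yl}acetic acid | C[C@H](CCCCCCCCCc1ccccc1)C[C@]1(C)C[C@H](C)[C@H](CC(=O)O)OO1 | target

**Totals**

Total step count: 12. Longest linear sequence: 12 steps (1 → 20).

**Steps most likely to fail**

Step 9. Dehydrogenation of the secondary carbinol to the cyclobutanone and scission toward the secondary carbon may compete with the desired ring opening, and oxygen capture at C6 has no face preference. The fallback builds the peroxide on an open chain; it sets out from 5 and comes back at 16. Ketone 5 is olefinated with the oxido ylide (2 equiv LiHMDS, THF) of the commercial salt [(2R)-3-hydroxy-2-methylpropyl]triphenylphosphonium bromide F1 to give the trisubstituted alkenol (2S,6R)-2,4,6-trimethyl-15-phenylpentadec-3-en-1-ol F2 as an E/Z mixture. Isayama–Mukaiyama hydroperoxysilylation (Co(acac)2, O2, Et3SiH, ClCH2CH2Cl) places the peroxide on the tertiary carbon and gives (2S,6R)-2,4,6-trimethyl-15-phenyl-4-[(triethylsilyl)peroxy]pentadecan-1-ol F3. Dess–Martin oxidation gives (2S,6R)-2,4,6-trimethyl-15-phenyl-4-[(triethylsilyl)peroxy]pentadecanal F4, and HF·pyridine releases 15, which closes to 16. C4 then comes from the chiral pool and steps 4 to 8 are not needed. C6 is still formed without face control, so the diastereomer separation in step 11 stays.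

Step 11. Attack on the peroxycarbenium ion may show poor facial selectivity at C3, or the cation may be lost by elimination or fragmentation under the Lewis acid.

Step 6. Methylation of the azaenolate may show low facial selectivity on a ring that already carries a quaternary centre of mixed configuration, or the α-centre may epimerise during hydrazone cleavage. The fallback replaces the auxiliary by a reagent-controlled reduction and a diastereomer separation; it sets out from 8 and comes back at 13. Ketone 8 is methylated without auxiliary (LDA, MeI, THF, −78 °C) to 2,4-dimethyl-2-[(2R)-2-methyl-11-phenylundecyl]cyclobutan-1-one F5 as a mixture at C4. Reduction with Me-CBS/BH3·SMe2 fixes the carbinol configuration by differentiating the quaternary from the tertiary α-carbon. The two C4 series then differ as cis and trans cyclobutanols, which are separated by chromatography, and the 4S isomer is taken on as 13 (single carbinol epimer).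

**Further compounds**

F1 | step 9 | [(2R)-3-hydroxy-2-methylpropyl]triphenylphosphonium bromide | C[C@H](CO)C[P+](c1ccccc1)(c1ccccc1)c1ccccc1.[Br-]
F2 | step 9 | (2S,6R)-2,4,6-trimethyl-15-phenylpentadec-3-en-1-ol (E/Z mixture) | C[C@H](CCCCCCCCCc1ccccc1)CC(C)=C[C@H](C)CO
F3 | step 9 | (2S,6R)-2,4,6-trimethyl-15-phenyl-4-[(triethylsilyl)peroxy]pentadecan-1-ol (C4 epimers) | C[C@H](CCCCCCCCCc1ccccc1)CC(C)(OO[Si](CC)(CC)CC)C[C@H](C)CO
F4 | step 9 | (2S,6R)-2,4,6-trimethyl-15-phenyl-4-[(triethylsilyl)peroxy]pentadecanal (C4 epimers) | C[C@H](CCCCCCCCCc1ccccc1)CC(C)(OO[Si](CC)(CC)CC)C[C@H](C)C=O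
F5 | step 6 | 2,4-dimethyl-2-[(2R)-2-methyl-11-phenylundecyl]cyclobutan-1-one (C2 and C4 epimers) | C[C@H](CCCCCCCCCc1ccccc1)CC1(C)CC(C)C1=O
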